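## Analysis of the target

Target 22 is the (E)-p-coumarate of a daucane diol. It is a hydroazulene in which a cyclopentane (ring A: C1, C2, C3, C4, C5) is trans-fused through C1–C5 to a cycloheptene (ring B: C1, C5, C6, C7, C8, C9, C10). The numbering used throughout is: C1 the quaternary, methyl-bearing fusion carbon; C2 and C3 methylenes; C4 the tertiary isopropyl carbinol; C5 the fusion CH; C6 the acylated carbinol; C7 a methylene; C8(Me)=C9 the only ring olefin; C10 the methylene that returns to C1.

The four stereocentres (1R,4R,5S,6S) are contiguous. On ring A the C1 methyl, the C4 hydroxyl and the C5–C6 bond share one face, while isopropyl, H5 and C10 lie on the other. On ring B the C6 oxygen is anti to the angular methyl and syn to H5.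

The sensitive groups are the tertiary alcohol β to C6 (dehydration or retro-aldol whenever C6 is a carbonyl), the trisubstituted olefin (acid-induced migration) and the phenolic cinnamate (base-labile ester, nucleophilic phenol). The difficulty is the crowded array C1–C5–C4: a quaternary carbon, a methine and a tertiary carbinol in a row, with no heteroatom near C1 to guide its asymmetric construction, and C6 attached to the middle of it.

The strategy rests on one feature. C1, with its methyl, the exocyclic C10 and its two ring neighbours C2 and C5, is the α-carbon of a methacrolein Diels–Alder adduct, and C4 with its isopropyl group lies 1,4 to it across C2–C3. A cyclohexene C1–C2–C3–C4=C6–C5 therefore holds six skeletal carbons in the right order. Cleaving C4=C6 gives a C4 ketone and a C6 aldehyde, and an aldol bond C4–C5 contracts the ring to ring A with the C4 carbinol and the C6 carbonyl in place.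

## Retrosynthetic reasoning

**Ester and phenol (22 ⇒ 21 ⇒ 16 + 19).** The C6–O acyl bond is cut first because the cinnamate is the most labile function and should be made last. The hindered tertiary C4–OH of diol 16 needs no protection. Only the phenol of the acid is masked (19, from p-coumaric acid 17), so that it cannot compete as a nucleophile. The forward reaction has to acylate a congested secondary alcohol without touching C4–OH.

**Ring B (16 ⇒ 15).** The C8=C9 double bond is cut by a retro ring-closing metathesis. This is the only olefin of the target, and metathesis fixes its position by construction, tolerates the free diol and forms the trans-fused seven-membered ring from two arms that are already trans on ring A. Closing ring B by hydroacylation of a C1-dienyl group with the C6 formyl group was weighed and not used. Hydrogen and acyl can add across such a diene in two senses (olefin at C8=C9 or at C9=C10), and C6 would still need a stereoselective reduction.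

**C6–C7 (15 ⇒ 13 + 14).** The homoallylic carbinol is opened to aldehyde 13 and the methallyl unit of 14. C6 is thus made from the formyl group that the aldol leaves behind. The forward Barbier-type addition has to set C6, and the neighbouring free C4–OH is used for chelation.

**C4–C5 (13 ⇒ 12).** The retro-aldol cut of ring A gives keto-aldehyde 12. This single bond creates the C4 carbinol and the C5 methine together and explains the 1,3 relation of the C4 and C6 oxygens. Forward, the aldehyde must act as donor (C5) and the isopropyl ketone as acceptor (C4), without loss of water, and with the formyl group ending trans to isopropyl and to the C10 arm.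

**C4=C6 (12 ⇒ 10).** Reconnecting the two carbonyls as an olefin gives cyclohexene 10. The forward ozonolysis must cleave the trisubstituted ring olefin and spare the allyl group.

**C10 side chain (10 ⇒ 8 ⇒ 7 ⇒ 5).** The allyl group is taken back to the formyl group of 5 through two one-carbon Wittig operations. C10 is the formyl carbon itself and ends as CH2; C9 comes from 6; the terminal carbon from 9 is later lost in the metathesis. Building the arm before ring cleavage means C10 never needs a protecting group.

**Cyclohexene (5 ⇒ 3 + 4).** The Diels–Alder disconnection cuts the σ-bonds C1–C5 and C2–C3. The enal C=C of 4 becomes the C1–C2 single bond, the diene C5=C6 double bond of 3 becomes the C5–C6 single bond, and the new olefin is C4=C6. It is made here because this is the one place where C1 can be created catalytically and enantioselectively from achiral, small components. The forward reaction needs face selection at the enal and para regiochemistry.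

**Diene (3 ⇒ 1 + 2).** The isopropyl–C4 bond is cut to a vinylic chloride and a Grignard reagent (Kumada coupling), which gives the diene in one step.

## Alternatives that were turned down

**Alternative 1:** Here C5–C6 and C1–C10 are cut on an intact ring A. In the forward key step a metalated thioacetal (C6 as a formyl-anion equivalent) adds to silyloxy enone A1 anti to the silyloxy group. The enolate is then alkylated at C1, anti to the new C6 substituent, by a (Z)-allylic halide that carries C10, C9, C8 with its methyl, and C7. This gives cyclopentanone A2; no ring is formed.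

- For it: it follows the well-understood trans,trans three-component coupling of 4-oxygenated cyclopentenones, sets C1 and C5 with their trans relation in one flask, and brings in the trisubstituted olefin with fixed geometry.
- Against it: the oxygen pattern is wrong for this target. The carbonyl of A2 sits at C2, a bare methylene in the target, and must be removed. The C4 oxygen is only a relay that must be oxidised and then attacked by an isopropyl nucleophile at a hindered, enolisable ketone. The intermediate enolate has a β-silyloxy leaving group and must be alkylated to a quaternary carbon, so elimination competes. Ring B still needs an intramolecular C6–C7 alkylation and a C6 reduction.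
- Comparison: on the security of the C1/C5 relation and on convergence it is stronger than the chosen plan, whose C5 configuration rests on an aldol. The chosen plan offers instead the correct oxidation pattern directly from ozonolysis–aldol, a catalytic asymmetric source of chirality, and several fewer redox and protecting-group operations.

**Alternative 2:** Here C1–C5 and C5–C6 are cut and ring B is traced to a benzene ring. Forward, an α-diazoketone tethered to a methoxy- and methyl-substituted arene is decomposed by a chiral dirhodium tetracarboxylate (divalent rhodium). The carbenoid carbon C5 adds across the aryl bond between the future C1 and C6, closing ring A, and the norcaradiene opens to cycloheptatriene A3.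

- For it: both rings arise in one step from a flat precursor, and the C6 oxygen, the C8 methyl and a C4 carbonyl are set by the arene substitution. It is the fastest route to a hydroazulene.
- Against it: A3 has no angular methyl. C1 is an sp2 carbon of a triene and would need a later conjugate methylation that creates the quaternary centre relative to C5. C5 itself is doubly activated and prone to epimerisation and hydrogen shifts. Three ring-B olefins must be reduced to one at C8=C9. Regiochemistry at the two non-equivalent ortho bonds and the level of asymmetric induction are open.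
- Comparison: it reaches the skeleton faster than the chosen route, but leaves the hardest centre unsolved. The chosen route fixes C1 first, methyl included, and never has more than one olefin in ring B.

**Alternative 3:** Here C7–C8 and C9–C10 are cut. C8, its methyl and C9 are removed as a three-carbon alkyne, and C10 becomes the methylene of a cyclopropane fused to ring A at C1–C5, with a 1-siloxyvinyl group (C6=C7) on C5. Forward, a rhodium carbonyl chloride catalyst (monovalent rhodium) opens the C5–C10 bond, the alkyne inserts, and reductive elimination gives cycloheptadiene A4 with the C8=C9 olefin and a C5=C6 silyl enol ether.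

- For it: it is the most direct and convergent construction of ring B of all four plans, more direct than the metathesis used here. It delivers the olefin, the C8 methyl and the C6 oxygen at once.
- Against it: the difficulty moves into the precursor, an enantiopure bicyclo[3.1.0]hexane with fully substituted C1 and C5 next to a protected tertiary C4 carbinol. The unsymmetrical alkyne can insert in two orientations. In A4, C5 is sp2, so the fusion configuration must be set afterwards by protonation of a tetrasubstituted enol ether flanked by two quaternary carbons, with no clear bias for the trans fusion.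
- Comparison: the chosen route gives up this convergence. In return it uses cheap achiral feedstocks, reaches its key step in one step, and sets C5 together with C4 and then C6 under direction by O4.

Key step: step 2

Remark on the chemistry (assumption): 1 is used as its commercial stabilised solution in xylene. The antipodes of the oxazaborolidine (step 2) and of proline (step 7) are assigned from the transition-state models named in those steps; both antipodes of each are commercial, so the opposite one would be used if the sense proved reversed.

## Route

Step 1
Reactants: 1 2-chlorobuta-1,3-diene; 2 isopropylmagnesium chloride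
Product: 3 2-(propan-2-yl)buta-1,3-diene
Conditions: NiCl2(dppp) (1 mol%; dppp = 1,3-bis(diphenylphosphino)propane), Et2O, 0 °C → reflux; fractional distillation
Reagents that add atoms: none
Why: Kumada–Corriu coupling of a vinylic (dienyl) chloride; the chelating diphosphine should let reductive elimination outrun β-hydride isomerisation of the isopropyl–nickel intermediate, and the volatile diene is separated from the higher-boiling solvent by distillation.

Step 2
Reactants: 3 2-(propan-2-yl)buta-1,3-diene; 4 methacrolein (2-methylprop-2-enal)
Product: 5 (1S)-1-methyl-4-(propan-2-yl)cyclohex-3-ene-1-carbaldehyde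
Conditions: (S)-o-tolyl-CBS oxazaborolidine [(S)-3,3-diphenyl-1-(2-methylphenyl)tetrahydro-1H,3H-pyrrolo[1,2-c][1,3,2]oxazaborole] (20 mol%), HN(SO2CF3)2 (17 mol%), CH2Cl2, −78 → −40 °C
Reagents that add atoms: none
Why: The N-protonated oxazaborolidine is a cationic boron Lewis acid that binds the formyl oxygen of 4, with the formyl C–H hydrogen-bonded to the ring oxygen, so that the s-trans enal lies over one phenyl group and only one enantioface is open. Diene 3 then adds in a concerted, asynchronous (4+2) cycloaddition; the closest known reaction type is the oxazaborolidinium-catalysed Diels–Alder reaction of 2-substituted acroleins with 2-substituted butadienes. The cyclohexene is closed suprafacially on both partners by the two new σ-bonds C2–C3 (the more advanced one) and C1–C5, while the former π-bonds become the C1–C2 and C5–C6 single bonds and the new olefin is C4=C6. C1 is the only new stereocentre and is set by the catalyst; with the (S)-catalyst the formyl C–H···O model predicts attack on the face that gives (S)-5. The step needs para regiochemistry, which follows because the enal β-carbon C2 bonds first to the diene terminus C3, placing developing positive charge on the isopropyl-substituted C4. Endo/exo selection is irrelevant because the diene has no terminal substituent. Low temperature and a slight deficit of acid relative to oxazaborolidine should suppress the uncatalysed background reaction and cationic oligomerisation of the diene.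

Step 3
Reactants: 5 (1S)-1-methyl-4-(propan-2-yl)cyclohex-3-ene-1-carbaldehyde; 6 (methoxymethyl)triphenylphosphonium chloride
Product: 7 (4S)-4-(2-methoxyethenyl)-4-methyl-1-(propan-2-yl)cyclohex-1-ene (E/Z mixture)
Conditions: 6, KOtBu, THF, 0 °C → rt
Reagents that add atoms: none
Why: Wittig olefination with a methoxymethylene ylide adds C9; the α-quaternary aldehyde cannot enolise or epimerise, and the enol ether geometry is irrelevant because both isomers hydrolyse to the same aldehyde.

Step 4
Reactants: 7 (4S)-4-(2-methoxyethenyl)-4-methyl-1-(propan-2-yl)cyclohex-1-ene
Product: 8 2-[(1S)-1-methyl-4-(propan-2-yl)cyclohex-3-en-1-yl]acetaldehyde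
Conditions: 2 M aq. HCl, THF, rt
Reagents that add atoms: water, O
Why: Enol ether hydrolysis (C-protonation at C10, hemiacetal collapse) leaves C10 as the methylene required in the target; dilute acid at room temperature should not move the trisubstituted ring olefin, and C1 is quaternary and cannot epimerise.

Step 5
Reactants: 8 2-[(1S)-1-methyl-4-(propan-2-yl)cyclohex-3-en-1-yl]acetaldehyde; 9 methyltriphenylphosphonium bromide
Product: 10 (4R)-4-methyl-1-(propan-2-yl)-4-(prop-2-en-1-yl)cyclohex-1-ene
Conditions: 9, KOtBu, THF, 0 °C → rt
Reagents that add atoms: none
Why: Wittig methylenation of an unhindered aldehyde completes the allyl arm C10–C9=CH2; the change of descriptor from S to R reflects CIP priorities only, not a change at C1.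

Step 6
Reactants: 10 (4R)-4-methyl-1-(propan-2-yl)-4-(prop-2-en-1-yl)cyclohex-1-ene
Product: 12 (3R)-3,7-dimethyl-6-oxo-3-(prop-2-en-1-yl)octanal, via secondary ozonide 11 (not isolated)
Conditions: O3 (about 1 equiv., stopped at the Sudan Red 7B end point), CH2Cl2, −78 °C; then PPh3, −78 °C → rt
Reagents that add atoms: ozone, [O-][O+]=O
Why: Chemoselective ozonolysis; electrophilic ozone should react much faster with the electron-rich trisubstituted ring olefin than with the monosubstituted allyl olefin, and the dye end point limits the dose. Reduction of the ozonide gives the C4 ketone and the C6 aldehyde without over-oxidation.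

Step 7
Reactants: 12 (3R)-3,7-dimethyl-6-oxo-3-(prop-2-en-1-yl)octanal
Product: 13 (1R,2R,5R)-2-hydroxy-5-methyl-2-(propan-2-yl)-5-(prop-2-en-1-yl)cyclopentane-1-carbaldehyde
Conditions: (R)-proline (20 mol%), CH2Cl2, rt; crude product used directly
Reagents that add atoms: none
Why: Amine-catalysed intramolecular aldol (5-enolexo aldolisation); proline condenses with the aldehyde but not with the hindered isopropyl ketone, so C5 is the donor and C4 the acceptor. In the acid-directed enamine transition state the ketone oxygen is held syn to the enamine carbon C6 and isopropyl points away, and (R)-proline is expected to open the C5 face that puts C6 syn to the C1 methyl and anti to the allyl arm. The addition is reversible and C5 is epimerisable, so the mixture should also drain to this isomer, in which the formyl group is trans to both isopropyl and allyl and hydrogen-bonded to O4–H.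

Step 8
Reactants: 13 (1R,2R,5R)-2-hydroxy-5-methyl-2-(propan-2-yl)-5-(prop-2-en-1-yl)cyclopentane-1-carbaldehyde; 14 3-bromo-2-methylprop-1-ene
Product: 15 (1R,2S,3R)-2-[(1S)-1-hydroxy-3-methylbut-3-en-1-yl]-3-methyl-1-(propan-2-yl)-3-(prop-2-en-1-yl)cyclopentan-1-ol
Conditions: In powder (2 equiv.), 14 (3 equiv.), THF/H2O 1:1, rt
Reagents that add atoms: none
Why: Barbier-type allylation with an allylindium reagent in water, which tolerates the free tertiary alcohol and avoids the basic conditions that would trigger retro-aldol. The metal should bridge O4 and the formyl oxygen in a six-membered chelate cis-fused to ring A, and the methallyl group should attack C6 on the convex face, anti to C1, which gives the (6S) carbinol.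

Step 9
Reactants: 15 (1R,2S,3R)-2-[(1S)-1-hydroxy-3-methylbut-3-en-1-yl]-3-methyl-1-(propan-2-yl)-3-(prop-2-en-1-yl)cyclopentan-1-ol
Product: 16 (3R,3aS,4S,8aR)-6,8a-dimethyl-3-(propan-2-yl)-1,2,3,3a,4,5,8,8a-octahydroazulene-3,4-diol
Conditions: RuCl2(=CHPh)(PCy3)(H2IMes) (second-generation Grubbs catalyst, 5 mol%), CH2Cl2 (0.005 M), 40 °C
Reagents that add atoms: none
Why: Ring-closing metathesis; the catalyst should load on the monosubstituted allyl olefin and close onto the 1,1-disubstituted olefin, giving the trisubstituted C8=C9 bond and ring B with loss of ethene. The two arms are trans on ring A, so the fusion is trans, free hydroxyls are tolerated and no stereocentre is touched.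

Step 10
Reactants: 17 p-coumaric acid
Product: 19 (2E)-3-[4-(tert-butyldimethylsilyloxy)phenyl]prop-2-enoic acid, via bis-silyl ester 18 (not isolated)
Conditions: TBSCl (2.3 equiv.), imidazole, DMF, rt; then AcOH/THF/H2O, rt
Reagents that add atoms: tert-butyldimethylsilyl chloride, CC(C)(C)[Si](C)(C)Cl
Why: Silylation of phenol and acid followed by selective hydrolysis of the far more labile silyl ester; the aryl silyl ether should survive the mild aqueous acid.

Step 11
Reactants: 16 (3R,3aS,4S,8aR)-6,8a-dimethyl-3-(propan-2-yl)-1,2,3,3a,4,5,8,8a-octahydroazulene-3,4-diol; 19 (2E)-3-[4-(tert-butyldimethylsilyloxy)phenyl]prop-2-enoic acid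
Product: 21 (3R,3aS,4S,8aR)-3-hydroxy-6,8a-dimethyl-3-(propan-2-yl)-1,2,3,3a,4,5,8,8a-octahydroazulen-4-yl (2E)-3-[4-(tert-butyldimethylsilyloxy)phenyl]prop-2-enoate, via mixed anhydride 20 (not isolated)
Conditions: 19, 2,4,6-Cl3C6H2COCl, Et3N, THF, rt; then 16, DMAP, toluene, rt → 50 °C
Reagents that add atoms: none
Why: Yamaguchi esterification; DMAP attacks the unhindered cinnamoyl carbonyl of the mixed anhydride, and the acylpyridinium should acylate the secondary C6–OH while the tertiary C4–OH stays free. The C6–O bond is not broken, so configuration is retained, and the E olefin is untouched.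

Step 12
Reactants: 21 (3R,3aS,4S,8aR)-3-hydroxy-6,8a-dimethyl-3-(propan-2-yl)-1,2,3,3a,4,5,8,8a-octahydroazulen-4-yl (2E)-3-[4-(tert-butyldimethylsilyloxy)phenyl]prop-2-enoate
Product: 22 (3R,3aS,4S,8aR)-3-hydroxy-6,8a-dimethyl-3-(propan-2-yl)-1,2,3,3a,4,5,8,8a-octahydroazulen-4-yl (2E)-3-(4-hydroxyphenyl)prop-2-enoate
Conditions: Bu4NF, AcOH (1:1), THF, 0 °C
Reagents that add atoms: none
Why: Fluoride cleavage of the aryl silyl ether; buffering with acetic acid keeps the phenoxide from cleaving or transferring the cinnamate, and the tertiary alcohol and the olefin are inert.

## Compound list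

1 | 2-chlorobuta-1,3-diene (chloroprene) | C=CC(Cl)=C | starting material
2 | isopropylmagnesium chloride | CC(C)[Mg]Cl | starting material
3 | 2-(propan-2-yl)buta-1,3-diene | C=CC(=C)C(C)C | intermediate
4 | methacrolein (2-methylprop-2-enal) | CC(=C)C=O | starting material
5 | (1S)-1-methyl-4-(propan-2-yl)cyclohex-3-ene-1-carbaldehyde | O=C[C@]1(C)CC=C(C(C)C)CC1 | intermediate
6 | (methoxymethyl)triphenylphosphonium chloride | COC[P+](c1ccccc1)(c1ccccc1)c1ccccc1.[Cl-] | starting material
7 | (4S)-4-(2-methoxyethenyl)-4-methyl-1-(propan-2-yl)cyclohex-1-ene (E/Z mixture) | COC=C[C@]1(C)CC=C(C(C)C)CC1 | intermediate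
8 | 2-[(1S)-1-methyl-4-(propan-2-yl)cyclohex-3-en-1-yl]acetaldehyde | O=CC[C@]1(C)CC=C(C(C)C)CC1 | intermediate
9 | methyltriphenylphosphonium bromide | C[P+](c1ccccc1)(c1ccccc1)c1ccccc1.[Br-] | starting material
10 | (4R)-4-methyl-1-(propan-2-yl)-4-(prop-2-en-1-yl)cyclohex-1-ene | C=CC[C@]1(C)CC=C(C(C)C)CC1 | intermediate
11 | secondary ozonide of 10, (4R)-4-methyl-1-(propan-2-yl)-4-(prop-2-en-1-yl)-7,8,9-trioxabicyclo[4.2.1]nonane (mixture at the bridgeheads) | C=CC[C@@]1(C)CCC2(C(C)C)OOC(C1)O2 | intermediate (not isolated)
12 | (3R)-3,7-dimethyl-6-oxo-3-(prop-2-en-1-yl)octanal | C=CC[C@](C)(CC=O)CCC(=O)C(C)C | intermediate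
13 | (1R,2R,5R)-2-hydroxy-5-methyl-2-(propan-2-yl)-5-(prop-2-en-1-yl)cyclopentane-1-carbaldehyde | C=CC[C@@]1(C)CC[C@@](O)(C(C)C)[C@@H]1C=O | intermediate
14 | 3-bromo-2-methylprop-1-ene (methallyl bromide) | C=C(C)CBr | starting material
15 | (1R,2S,3R)-2-[(1S)-1-hydroxy-3-methylbut-3-en-1-yl]-3-methyl-1-(propan-2-yl)-3-(prop-2-en-1-yl)cyclopentan-1-ol | C=CC[C@@]1(C)CC[C@@](O)(C(C)C)[C@@H]1[C@@H](O)CC(C)=C | intermediate
16 | (3R,3aS,4S,8aR)-6,8a-dimethyl-3-(propan-2-yl)-1,2,3,3a,4,5,8,8a-octahydroazulene-3,4-diol | CC1=CC[C@@]2(C)CC[C@@](O)(C(C)C)[C@@H]2[C@@H](O)C1 | intermediate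
17 | p-coumaric acid, (2E)-3-(4-hydroxyphenyl)prop-2-enoic acid | OC(=O)/C=C/c1ccc(O)cc1 | starting material
18 | tert-butyldimethylsilyl (2E)-3-[4-(tert-butyldimethylsilyloxy)phenyl]prop-2-enoate | CC(C)(C)[Si](C)(C)OC(=O)/C=C/c1ccc(O[Si](C)(C)C(C)(C)C)cc1 | intermediate (not isolated)
19 | (2E)-3-[4-(tert-butyldimethylsilyloxy)phenyl]prop-2-enoic acid | OC(=O)/C=C/c1ccc(O[Si](C)(C)C(C)(C)C)cc1 | intermediate
20 | (2E)-3-[4-(tert-butyldimethylsilyloxy)phenyl]prop-2-enoic 2,4,6-trichlorobenzoic anhydride | O=C(/C=C/c1ccc(O[Si](C)(C)C(C)(C)C)cc1)OC(=O)c1c(Cl)cc(Cl)cc1Cl | intermediate (not isolated)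
21 | (3R,3aS,4S,8aR)-3-hydroxy-6,8a-dimethyl-3-(propan-2-yl)-1,2,3,3a,4,5,8,8a-octahydroazulen-4-yl (2E)-3-[4-(tert-butyldimethylsilyloxy)phenyl]prop-2-enoate | CC1=CC[C@@]2(C)CC[C@@](O)(C(C)C)[C@@H]2[C@@H](OC(=O)/C=C/c2ccc(O[Si](C)(C)C(C)(C)C)cc2)C1 | intermediate
22 | (3R,3aS,4S,8aR)-3-hydroxy-6,8a-dimethyl-3-(propan-2-yl)-1,2,3,3a,4,5,8,8a-octahydroazulen-4-yl (2E)-3-(4-hydroxyphenyl)prop-2-enoate | CC1=CC[C@@]2(C)CC[C@@](O)(C(C)C)[C@@H]2[C@@H](OC(=O)/C=C/c2ccc(O)cc2)C1 | target

## Step count and least certain steps

Total step count: 12. Longest linear sequence: 11 steps (steps 1–9, 11 and 12); step 10 is a one-step side branch.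

**Step 2 (key step).** The most likely failure is incomplete enantioface discrimination or para/meta control with a small acyclic 2-alkyl diene, together with acid-initiated oligomerisation of 3 at the low temperature that the selectivity requires. The fallback sets out from 3 and 4 and returns at 5 by resolution instead of asymmetric catalysis. A BF3·OEt2-catalysed Diels–Alder reaction gives racemic aldehyde F1, and NaClO2/NaH2PO4/2-methylbut-2-ene oxidation gives racemic acid F2. Crystallisation with 1-phenylethylamine of the required handedness gives the salt F3 of the (S)-acid as the less soluble diastereomer. Acidification frees (S)-acid F4, LiAlH4 reduces it to (S)-alcohol F5, and Dess–Martin oxidation gives 5.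

**Step 7.** Loss of water from the adduct through the enamine (elimination of the tertiary hydroxyl to a cyclopentene carbaldehyde), retro-aldol during isolation, or a mismatched pairing of catalyst and substrate face would erode the yield or the diastereomer ratio. The adduct is crowded, flanked by two fully substituted carbons. The fallback sets out from 12 and returns at 13, and takes the labile β-hydroxy aldehyde out of the isolation. The aldolisation is run with an achiral amine salt (pyrrolidine/AcOH, 0 °C) and the equilibrium mixture is reduced in the same flask with NaBH4. The adduct is thus trapped as the stable diol F6, which can be purified and separated from diastereomers. TEMPO/PhI(OAc)2 then oxidises only its primary alcohol back to 13 immediately before step 8.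

**Step 8.** Poor facial selectivity at C6 is the risk, if the chelate between the tertiary O4 and the formyl oxygen is loose in water and an open transition state competes, giving the C6 epimer F7. The fallback sets out from 15 (as its mixture with F7) and returns at 16. The mixture is taken through the conditions of step 9 to 16 and its bicyclic C6 epimer F8. Dess–Martin oxidation converts both to the single hydroxy ketone F9. Me4NBH(OAc)3 in MeCN/AcOH then delivers hydride intramolecularly from O4, on the face of C6 that gives 16.

**Step 6.** Loss of chemoselectivity, with ozone also cleaving the allyl olefin, or over-oxidation of the aldehyde. The fallback sets out from 10 and returns at 12. mCPBA epoxidises only the trisubstituted olefin to epoxide F10, and H5IO6 in aqueous THF cleaves the epoxide to 12.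

**Step 11.** Slow acylation of the congested C6–OH, which lets side reactions of the activated cinnamate (conjugate addition, silyl loss) compete. The fallback sets out from 16 and returns at 21. The small diethylphosphonoacetic acid is attached first (DCC, DMAP) to give phosphonoacetate F11. A Horner–Wadsworth–Emmons reaction with 4-(tert-butyldimethylsilyloxy)benzaldehyde (LiCl, DBU, MeCN) then builds the (E)-cinnamate on the ester to give 21.

**Step 1.** Isomerisation of the secondary alkyl–nickel intermediate (n-propyl diene) and losses on isolating the volatile diene. The fallback sets out from commercial 3-methylbut-1-yne and ethene and arrives at 3: ene–yne cross-metathesis with RuCl2(=CHPh)(PCy3)(H2IMes) gives 3 directly, with no new intermediate (F0).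

## Further compounds

F0 | step 1 | none | none
F1 | step 2 | racemic 1-methyl-4-(propan-2-yl)cyclohex-3-ene-1-carbaldehyde | O=CC1(C)CC=C(C(C)C)CC1
F2 | step 2 | racemic 1-methyl-4-(propan-2-yl)cyclohex-3-ene-1-carboxylic acid | OC(=O)C1(C)CC=C(C(C)C)CC1
F3 | step 2 | 1-phenylethylammonium (1S)-1-methyl-4-(propan-2-yl)cyclohex-3-ene-1-carboxylate (one enantiomer of the amine; the SMILES omits its configuration) | CC([NH3+])c1ccccc1.[O-]C(=O)[C@]1(C)CC=C(C(C)C)CC1
F4 | step 2 | (1S)-1-methyl-4-(propan-2-yl)cyclohex-3-ene-1-carboxylic acid | OC(=O)[C@]1(C)CC=C(C(C)C)CC1
F5 | step 2 | [(1S)-1-methyl-4-(propan-2-yl)cyclohex-3-en-1-yl]methanol | OC[C@]1(C)CC=C(C(C)C)CC1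
F6 | step 7 | (1R,2S,3R)-2-(hydroxymethyl)-3-methyl-1-(propan-2-yl)-3-(prop-2-en-1-yl)cyclopentan-1-ol | C=CC[C@@]1(C)CC[C@@](O)(C(C)C)[C@@H]1CO
F7 | step 8 | (1R,2S,3R)-2-[(1R)-1-hydroxy-3-methylbut-3-en-1-yl]-3-methyl-1-(propan-2-yl)-3-(prop-2-en-1-yl)cyclopentan-1-ol | C=CC[C@@]1(C)CC[C@@](O)(C(C)C)[C@@H]1[C@H](O)CC(C)=C
F8 | step 8 | (3R,3aS,4R,8aR)-6,8a-dimethyl-3-(propan-2-yl)-1,2,3,3a,4,5,8,8a-octahydroazulene-3,4-diol | CC1=CC[C@@]2(C)CC[C@@](O)(C(C)C)[C@@H]2[C@H](O)C1
F9 | step 8 | (3R,3aR,8aR)-3-hydroxy-6,8a-dimethyl-3-(propan-2-yl)-2,3,3a,5,8,8a-hexahydroazulen-4(1H)-one | CC1=CC[C@@]2(C)CC[C@@](O)(C(C)C)[C@@H]2C(=O)C1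
F10 | step 6 | (4R)-4-methyl-1-(propan-2-yl)-4-(prop-2-en-1-yl)-7-oxabicyclo[4.1.0]heptane (epoxide diastereomers) | C=CC[C@]1(C)CC2OC2(C(C)C)CC1
F11 | step 11 | (3R,3aS,4S,8aR)-3-hydroxy-6,8a-dimethyl-3-(propan-2-yl)-1,2,3,3a,4,5,8,8a-octahydroazulen-4-yl 2-(diethoxyphosphoryl)acetate | CC1=CC[C@@]2(C)CC[C@@](O)(C(C)C)[C@@H]2[C@@H](OC(=O)CP(=O)(OCC)OCC)C1
A1 | alternative 1 | (R)-4-(tert-butyldimethylsilyloxy)-2-methylcyclopent-2-en-1-one | CC1=C[C@H](O[Si](C)(C)C(C)(C)C)CC1=O
A2 | alternative 1 | 4-(tert-butyldimethylsilyloxy)-3-(1,3-dithian-2-yl)-2-methyl-2-[(2Z)-3-methyl-4-(pivaloyloxy)but-2-en-1-yl]cyclopentan-1-one (C1 and C5 set) | C/C(COC(=O)C(C)(C)C)=C/C[C@@]1(C)C(=O)C[C@@H](O[Si](C)(C)C(C)(C)C)[C@@H]1C2SCCCS2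
A3 | alternative 2 | 8-methoxy-6-methyl-3,8a-dihydroazulen-1(2H)-one | COC1=CC(C)=CC=C2CCC(=O)[C@H]12
A4 | alternative 3 | bicyclic C6 tert-butyldimethylsilyl enol ether with C4 triethylsilyl ether (product of the (5+2) cycloaddition) | CC1=CC[C@@]2(C)CC[C@@](O[Si](CC)(CC)CC)(C(C)C)C2=C(O[Si](C)(C)C(C)(C)C)C1
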